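(The numbers in the tables are calculated for an exercise.)

At early times the theta flask, which is the flask asked about, showed me little: target read 1.6% after 0.333 min and 1.4% after 0.667 min, with a scatter of 0.5 percentage points.

| setting | theta | zeta | flask |
|---|---|---|---|
| starting material | 0.011 M | 0.017 M | 0.011 M |
| second substrate | 0.044 M | 0.044 M | 0.0440 M |
| enzyme | 0.10 µM | 0.10 µM | 0.10 µM |
| impurity | 0.058 µM | 0.058 µM | 0.058 µM |
| remark | the very flask that is asked about, followed so far | run made earlier |  |

| run | time / min | target / % | starting material / % |
|---|---|---|---|
| theta | 0.333 | 1.6 | 99.4 |
| theta | 0.667 | 1.4 | 98.6 |
| theta | 1.50 | 3.3 | 97.2 |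
| theta | 4.00 | 7.1 | 93.8 |
| zeta | 2.00 | 3.2 | 96.7 |
| zeta | 4.00 | 5.5 | 94.1 |
| zeta | 5.00 | 6.0 | 93.5 |
| zeta | 8.00 | 9.5 | 90.8 |

(readings scatter by 0.5 percentage points)

- apparent order in second substrate when 5.0% of the starting material are converted (percent change of the rate of making target for one percent more second substrate charged)
- factor on the rate of making target when 5.0% of the starting material are converted if second substrate is charged twice over

- no earlier run changes the charge of second substrate; that part of a forecast is a guess

So I began from the end state of the catalyst and folded the charges into one number, the dead share 0.580, which is c(impurity)/c(enzyme), the fraction of the catalyst lost if each impurity kills one enzyme. On that count impurity was the limiting reagent of the loss, and I reckoned 0.420 of the catalyst to stay working. Second substrate does not enter this number, so I expected the dead share to cancel from the order.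

One number was not enough, since it tells how much catalyst works but not what the working part is doing. Counting target made plus starting material lost at 4.00 min, the zeta run had turned over 1.32 times the theta amount on 1.55 times the charge. That gives a rough reading of 0.646 for the order in starting material. If second substrate joins enzyme already holding starting material, and the binding steps stand near balance, its order is not lower than that of starting material, so I reckoned between 0.646 and one.

The forecast gave an order of 0.5, lower than my bottom end, and a factor of 1.35, expecting “a fractional order between 0 and 1”.

The flask gave an order of 0.90 and a factor of 1.89.

    ternary complex → enzyme + target (k = 534 s⁻¹)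
    starting material + enzyme ⇌ starting complex (K = 52.0 M⁻¹, k = 7.56 × 10⁵ M⁻¹ s⁻¹)
    enzyme + impurity → spent catalyst (k = 1.25 × 10⁶ M⁻¹ s⁻¹)
    second substrate + starting complex ⇌ ternary complex (K = 9.50 M⁻¹, k = 61500 M⁻¹ s⁻¹)

In the flask, spent catalyst stood at 57.9% of the catalyst at 5.0% conversion, level with the dead share. In the flask, ternary complex, at 4.81% of the catalyst after 5.00 min, was 11.5% of the working part. At 4.59 min in the flask, ternary complex fell back 12 times faster than it went on to target. The zeta run carried the same dead share, 0.580, so there too I count 0.420 of the catalyst as working.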